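**Retrosynthetic overview**

1. Carotenoid locants are used: ring A is the hydroxylated, acetylenic cyclohexene (C1 = CMe2, C3 = CHOH, C5=C6, alkyne C7≡C8) and ring B is the diol ring (primed locants). The chain is cut at C11=C12 and C11'=C12' (two Wittig olefinations) into the ring A C15 phosphonium salt 16, the C10 dialdehyde 27 and the ring B C15 phosphonium salt 26.
2. Ring A: the C6–C7 bond comes from Sonogashira coupling of enol triflate 12 with enynol 13; the C3–O bond comes from a C3–acyl group by Baeyer–Villiger oxidation with retention.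
3. Key disconnection: ring A is a cyclohexene whose C5=C6 bond lies between C4H2 and the quaternary C1, which makes it a Diels–Alder retron once the sp carbon on C6 is exchanged for silyloxy. Diene 5 (C4=C5–C6(OSi)=C1) and acrylate 6 (C2=C3) give the bonds C1–C2 and C3–C4, the C3 stereocentre, and a carboxyl group para to the C6 oxygen.
4. Ring B: bought as β-cyclocitral 17; asymmetric epoxidation of 18, epoxide hydrolysis with inversion at C5', then Horner–Wadsworth–Emmons extension to C15.
5. Ring order: ring A is the only carbocycle that is formed (step 4); the oxirane on ring B is formed in step 12 and opened in step 13.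

Key step: step 4

Assumption: (2E)-3-methylpent-2-en-4-yn-1-ol, (2E,4E,6E)-2,7-dimethylocta-2,4,6-trienedial, β-cyclocitral and the C5 phosphonate 22 are taken as commercial; the final carotenoid is handled in the dark under inert gas.

**Ring A half (steps 1–10)**

Step 1
Reactants: 1 2-methylpropanal; 2 (prop-1-en-2-yl)magnesium bromide
Product: 3 rac-2,4-dimethylpent-1-en-3-ol
Conditions: THF, 0 °C → rt; then H2O
Reagents that add atoms: none
Why: Grignard 1,2-addition of an alkenylmagnesium halide to an aldehyde; the carbinol centre is racemic and is removed in step 2.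

Step 2
Reactants: 3 rac-2,4-dimethylpent-1-en-3-ol
Product: 4 2,4-dimethylpent-1-en-3-one
Conditions: 2-iodoxybenzoic acid (IBX), EtOAc, 75 °C; filtration, careful distillation
Reagents that add atoms: none
Why: IBX oxidation of a secondary allylic alcohol to the enone, with a reagent that is filtered off so that the volatile ketone needs no aqueous work-up.

Step 3
Reactants: 4 2,4-dimethylpent-1-en-3-one
Product: 5 [(2,4-dimethylpenta-1,3-dien-3-yl)oxy]tri(propan-2-yl)silane
Conditions: iPr3SiOTf, Et3N, CH2Cl2, 0 °C → rt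
Reagents that add atoms: tri(propan-2-yl)silyl trifluoromethanesulfonate, CC(C)[Si](OS(=O)(=O)C(F)(F)F)(C(C)C)C(C)C
Why: Soft enolisation with O-silylation; the isopropyl methine is the only enolisable hydrogen, so a single 2-silyloxydiene forms and its CMe2 terminus has no E/Z issue.

Step 4
Reactants: 5 [(2,4-dimethylpenta-1,3-dien-3-yl)oxy]tri(propan-2-yl)silane; 6 2,2,2-trifluoroethyl prop-2-enoate
Product: 7 2,2,2-trifluoroethyl (1R)-3,5,5-trimethyl-4-{[tri(propan-2-yl)silyl]oxy}cyclohex-3-ene-1-carboxylate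
Conditions: 20 mol % (R)-3,3-diphenyl-1-(2-methylphenyl)tetrahydro-1H,3H-pyrrolo[1,2-c][1,3,2]oxazaborole protonated by HN(SO2CF3)2, CH2Cl2, −78 → −20 °C
Reagents that add atoms: none
Why: The cationic oxazaborolidinium binds the acrylate carbonyl and lowers its LUMO, and the 2-silyloxydiene adds in a concerted but strongly asynchronous [4+2] in which the enol-ether β-carbon (the CMe2 terminus) bonds first to the unsubstituted acrylate CH2 and the acrylate α-carbon then closes on the diene CH2 terminus. The closest known reaction type is the oxazaborolidinium-catalysed enantioselective Diels–Alder reaction of 2-(triisopropylsilyloxy)buta-1,3-diene with 2,2,2-trifluoroethyl acrylate. Ring A is closed by an intermolecular [4+2] cycloaddition; should the second bond lag behind, it forms as a 6-endo-trig Michael closure of the boron-bound ester enolate onto the silyl-activated isopropenyl ketone and gives the same product. The only new stereocentre (C1 of 7, later C3 of the target) is set by the catalyst, which shields one face of the bound acrylate; the (R)-catalyst is chosen because it is the antipode that delivers (S)-cyclohex-3-enecarboxylate from buta-1,3-diene, which is the same acrylate face and reads (1R) here because the gem-dimethyl carbon exchanges the CIP ranks of the two ring CH2 groups. The step needs only enantiofacial selectivity on the dienophile (endo/exo is immaterial because no second stereocentre is formed) and para regioselectivity, which the 2-silyloxy group secures by making the CMe2 terminus the nucleophilic end. The bulky iPr3Si group is there to suppress silyl transfer, which would open a racemic silyl-cation-catalysed background path.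

Step 5
Reactants: 7 2,2,2-trifluoroethyl (1R)-3,5,5-trimethyl-4-{[tri(propan-2-yl)silyl]oxy}cyclohex-3-ene-1-carboxylate
Product: 9 2,2,2-trifluoroethyl (1R)-3,5,5-trimethyl-4-[(trifluoromethanesulfonyl)oxy]cyclohex-3-ene-1-carboxylate, via caesium enolate 8 (not isolated)
Conditions: CsF, PhN(SO2CF3)2, 1,2-dimethoxyethane, rt
Reagents that add atoms: N-phenylbis(trifluoromethanesulfonimide), O=S(=O)(N(c1ccccc1)S(=O)(=O)C(F)(F)F)C(F)(F)F; caesium fluoride, [Cs+].[F-] (caesium only in intermediate 8)
Why: Fluoride-induced conversion of a silyl enol ether into an enol triflate; the regio-defined enolate is trapped on oxygen as it forms, and the ester α-hydrogen is too weakly acidic to be removed by this hindered ketone enolate, so C1 should not epimerise.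

Step 6
Reactants: 9 2,2,2-trifluoroethyl (1R)-3,5,5-trimethyl-4-[(trifluoromethanesulfonyl)oxy]cyclohex-3-ene-1-carboxylate
Product: 11 (4R)-4-acetyl-2,6,6-trimethylcyclohex-1-en-1-yl trifluoromethanesulfonate, via N-methoxy-N-methylamide 10 (not isolated)
Conditions: MeONHMe·HCl, iPrMgCl, THF, −20 °C; then MeMgBr, 0 °C; then H2O
Reagents that add atoms: methylmagnesium bromide, C[Mg]Br; N,O-dimethylhydroxylamine hydrochloride, CNOC.Cl (its atoms are in intermediate 10 only)
Why: One-pot aminolysis of the activated ester by the magnesium amide followed by Weinreb ketone synthesis, in which the chelated tetrahedral adduct stops at the ketone; enol triflates do not react with Grignard reagents without a transition-metal catalyst, and the stereocentre is not touched.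

Step 7
Reactants: 11 (4R)-4-acetyl-2,6,6-trimethylcyclohex-1-en-1-yl trifluoromethanesulfonate
Product: 12 (1R)-3,5,5-trimethyl-4-[(trifluoromethanesulfonyl)oxy]cyclohex-3-en-1-yl acetate
Conditions: mCPBA, NaHCO3, CH2Cl2, rt → 40 °C
Reagents that add atoms: 3-chloroperoxybenzoic acid, OOC(=O)c1cccc(Cl)c1
Why: Baeyer–Villiger oxidation in which the secondary ring carbon migrates in preference to methyl with retention of configuration, so the acetyl group becomes the acetate of the (R)-carbinol; the tetrasubstituted enol triflate is too electron-poor to be epoxidised.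

Step 8
Reactants: 12 (1R)-3,5,5-trimethyl-4-[(trifluoromethanesulfonyl)oxy]cyclohex-3-en-1-yl acetate; 13 (2E)-3-methylpent-2-en-4-yn-1-ol
Product: 14 (1R)-4-[(3E)-5-hydroxy-3-methylpent-3-en-1-yn-1-yl]-3,5,5-trimethylcyclohex-3-en-1-yl acetate
Conditions: Pd(PPh3)4 (5 mol %), CuI (10 mol %), Et3N, DMF, rt → 40 °C
Reagents that add atoms: none
Why: Sonogashira coupling of a 2,6,6-trimethylcyclohexenyl triflate with a terminal enyne, a coupling that is well established for this hindered triflate type; the (E)-alkene of 13 and the acetate are not affected.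

Step 9
Reactants: 14 (1R)-4-[(3E)-5-hydroxy-3-methylpent-3-en-1-yn-1-yl]-3,5,5-trimethylcyclohex-3-en-1-yl acetate
Product: 15 (1R)-4-[(3E)-5-hydroxy-3-methylpent-3-en-1-yn-1-yl]-3,5,5-trimethylcyclohex-3-en-1-ol
Conditions: K2CO3 (0.2 equiv), MeOH, rt
Reagents that add atoms: none
Why: Base-catalysed transesterification (methanolysis) of the secondary acetate, which touches no stereocentre and no double bond.

Step 10
Reactants: 15 (1R)-4-[(3E)-5-hydroxy-3-methylpent-3-en-1-yn-1-yl]-3,5,5-trimethylcyclohex-3-en-1-ol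
Product: 16 {(2E)-5-[(4R)-4-hydroxy-2,6,6-trimethylcyclohex-1-en-1-yl]-3-methylpent-2-en-4-yn-1-yl}(triphenyl)phosphonium bromide
Conditions: Ph3P·HBr, MeOH, 0 °C → rt, dark
Reagents that add atoms: triphenylphosphine hydrobromide, [PH+](c1ccccc1)(c1ccccc1)c1ccccc1.[Br-]
Why: Acid-assisted substitution of the primary allylic alcohol by triphenylphosphine (standard formation of carotenoid Wittig salts); the secondary ring hydroxyl is not ionised under these conditions.

**Ring B half (steps 11–17)**

Step 11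
Reactants: 17 2,6,6-trimethylcyclohex-1-ene-1-carbaldehyde
Product: 18 (2,6,6-trimethylcyclohex-1-en-1-yl)methanol
Conditions: NaBH4, MeOH, 0 °C
Reagents that add atoms: none
Why: Borohydride 1,2-reduction of a hindered enal to the allylic alcohol; no stereocentre is formed.

Step 12
Reactants: 18 (2,6,6-trimethylcyclohex-1-en-1-yl)methanol
Product: 19 [(1S,6S)-2,2,6-trimethyl-7-oxabicyclo[4.1.0]heptan-1-yl]methanol
Conditions: Ti(OiPr)4 (10 mol %), L-(+)-diethyl tartrate (12 mol %), t-BuOOH, 4 Å molecular sieves, CH2Cl2, −20 °C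
Reagents that add atoms: tert-butyl hydroperoxide, CC(C)(C)OO
Why: Sharpless asymmetric epoxidation; the titanium complex of L-(+)-tartrate delivers oxygen to the alkene face that gives (2S,3S)-epoxides from geraniol-type allylic alcohols, which corresponds to the (1S,6S)-oxirane here, so both new stereocentres are set by the reagent.

Step 13
Reactants: 19 [(1S,6S)-2,2,6-trimethyl-7-oxabicyclo[4.1.0]heptan-1-yl]methanol
Product: 20 (1S,2R)-1-(hydroxymethyl)-2,6,6-trimethylcyclohexane-1,2-diol
Conditions: HClO4 (cat.), THF/H2O, 0 °C → rt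
Reagents that add atoms: water, O
Why: Acid-catalysed epoxide hydrolysis; water attacks the methyl-bearing oxirane carbon with inversion, because the other carbon is neopentylic and deactivated by the hydroxymethyl group, and the retained C–O bond fixes the trans-diol.

Step 14
Reactants: 20 (1S,2R)-1-(hydroxymethyl)-2,6,6-trimethylcyclohexane-1,2-diol
Product: 21 (1R,2R)-1,2-dihydroxy-2,6,6-trimethylcyclohexane-1-carbaldehyde
Conditions: 2-iodoxybenzoic acid (IBX), DMSO, rt; used crude
Reagents that add atoms: none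
Why: IBX oxidation of the primary alcohol, which leaves tertiary alcohols alone and does not cleave vicinal diols; the α-carbon is quaternary and cannot epimerise (the descriptor changes only through CIP ranking).

Step 15
Reactants: 21 (1R,2R)-1,2-dihydroxy-2,6,6-trimethylcyclohexane-1-carbaldehyde; 22 ethyl (2E)-4-(diethoxyphosphoryl)-3-methylbut-2-enoate
Product: 24 ethyl (2E,4E)-5-[(1R,2R)-1,2-dihydroxy-2,6,6-trimethylcyclohexyl]-3-methylpenta-2,4-dienoate, via lithiated phosphonate 23 (not isolated)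
Conditions: 22, LiN(SiMe3)2, THF, −78 °C; then 21, −78 → 0 °C
Reagents that add atoms: lithium bis(trimethylsilyl)amide, [Li+].C[Si](C)(C)[N-][Si](C)(C)C (lithium only in intermediate 23)
Why: Horner–Wadsworth–Emmons olefination with the vinylogous phosphonate carbanion, which is less basic than a tertiary alkoxide so the free diol should stay protonated; the new C=C should form E (stabilised carbanion) and any (2Z) isomer is removed by chromatography.

Step 16
Reactants: 24 ethyl (2E,4E)-5-[(1R,2R)-1,2-dihydroxy-2,6,6-trimethylcyclohexyl]-3-methylpenta-2,4-dienoate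
Product: 25 (1R,2R)-1-[(1E,3E)-5-hydroxy-3-methylpenta-1,3-dien-1-yl]-2,6,6-trimethylcyclohexane-1,2-diol
Conditions: iBu2AlH (5 equiv), CH2Cl2, −78 °C; aq. KNaC4H4O6 work-up
Reagents that add atoms: none
Why: Aluminium hydride 1,2-reduction of the dienoate to the allylic alcohol; two equivalents of hydride are consumed by the hydroxyl groups and no stereocentre is involved.

Step 17
Reactants: 25 (1R,2R)-1-[(1E,3E)-5-hydroxy-3-methylpenta-1,3-dien-1-yl]-2,6,6-trimethylcyclohexane-1,2-diol
Product: 26 {(2E,4E)-5-[(1R,2R)-1,2-dihydroxy-2,6,6-trimethylcyclohexyl]-3-methylpenta-2,4-dien-1-yl}(triphenyl)phosphonium bromide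
Conditions: Ph3P·HBr, MeOH, 0 °C → rt
Reagents that add atoms: triphenylphosphine hydrobromide, [PH+](c1ccccc1)(c1ccccc1)c1ccccc1.[Br-]
Why: Same phosphonium salt formation as in step 10; the tertiary allylic hydroxyl is deactivated towards ionisation by the vicinal hydroxyl, in line with the acid stability of carotenoid 5,6-diols.

**Assembly (steps 18–19)**

Step 18
Reactants: 26 {(2E,4E)-5-[(1R,2R)-1,2-dihydroxy-2,6,6-trimethylcyclohexyl]-3-methylpenta-2,4-dien-1-yl}(triphenyl)phosphonium bromide; 27 (2E,4E,6E)-2,7-dimethylocta-2,4,6-trienedial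
Product: 29 (2E,4E,6E,8E,10E,12E)-13-[(1R,2R)-1,2-dihydroxy-2,6,6-trimethylcyclohexyl]-2,7,11-trimethyltrideca-2,4,6,8,10,12-hexaenal, via phosphorus ylide 28 (not isolated)
Conditions: 27 (3 equiv), NaOMe (slow addition), MeOH/CH2Cl2, 0 °C; then EtOAc, 70 °C; excess 27 recovered
Reagents that add atoms: none
Why: Wittig olefination with a semi-stabilised allylic ylide; the excess of dialdehyde should secure mono-olefination, and the hindered Z isomer at the new double bond should revert to E on gentle heating.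

Step 19
Reactants: 29 (2E,4E,6E,8E,10E,12E)-13-[(1R,2R)-1,2-dihydroxy-2,6,6-trimethylcyclohexyl]-2,7,11-trimethyltrideca-2,4,6,8,10,12-hexaenal; 16 {(2E)-5-[(4R)-4-hydroxy-2,6,6-trimethylcyclohex-1-en-1-yl]-3-methylpent-2-en-4-yn-1-yl}(triphenyl)phosphonium bromide
Product: 31 (3R,5'R,6'R)-7,8-didehydro-5',6'-dihydro-β,β-carotene-3,5',6'-triol (the target), via phosphorus ylide 30 (not isolated)
Conditions: NaOMe, MeOH/CH2Cl2, 0 °C → rt; then heptane/EtOH, 75 °C, dark; crystallisation
Reagents that add atoms: none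
Why: Second Wittig olefination, which closes the C11=C12 bond; free hydroxyl groups are tolerated, no stereocentre is touched, and thermal equilibration should convert the hindered 11Z isomer into the all-E polyene.

**Compound list**

1 | 2-methylpropanal | CC(C)C=O | starting material
2 | (prop-1-en-2-yl)magnesium bromide | CC(=C)[Mg]Br | starting material
3 | rac-2,4-dimethylpent-1-en-3-ol | CC(C)C(O)C(C)=C | intermediate
4 | 2,4-dimethylpent-1-en-3-one | CC(C)C(=O)C(C)=C | intermediate
5 | [(2,4-dimethylpenta-1,3-dien-3-yl)oxy]tri(propan-2-yl)silane | CC(C)=C(O[Si](C(C)C)(C(C)C)C(C)C)C(C)=C | intermediate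
6 | 2,2,2-trifluoroethyl prop-2-enoate | C=CC(=O)OCC(F)(F)F | starting material
7 | 2,2,2-trifluoroethyl (1R)-3,5,5-trimethyl-4-{[tri(propan-2-yl)silyl]oxy}cyclohex-3-ene-1-carboxylate | CC1=C(O[Si](C(C)C)(C(C)C)C(C)C)C(C)(C)C[C@H](C(=O)OCC(F)(F)F)C1 | intermediate
8 | caesium (4R)-2,6,6-trimethyl-4-[(2,2,2-trifluoroethoxy)carbonyl]cyclohex-1-en-1-olate | CC1=C([O-])C(C)(C)C[C@H](C(=O)OCC(F)(F)F)C1.[Cs+] | intermediate
9 | 2,2,2-trifluoroethyl (1R)-3,5,5-trimethyl-4-[(trifluoromethanesulfonyl)oxy]cyclohex-3-ene-1-carboxylate | CC1=C(OS(=O)(=O)C(F)(F)F)C(C)(C)C[C@H](C(=O)OCC(F)(F)F)C1 | intermediate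
10 | (1R)-N-methoxy-N,3,5,5-tetramethyl-4-[(trifluoromethanesulfonyl)oxy]cyclohex-3-ene-1-carboxamide | CC1=C(OS(=O)(=O)C(F)(F)F)C(C)(C)C[C@H](C(=O)N(C)OC)C1 | intermediate
11 | (4R)-4-acetyl-2,6,6-trimethylcyclohex-1-en-1-yl trifluoromethanesulfonate | CC1=C(OS(=O)(=O)C(F)(F)F)C(C)(C)C[C@H](C(C)=O)C1 | intermediate
12 | (1R)-3,5,5-trimethyl-4-[(trifluoromethanesulfonyl)oxy]cyclohex-3-en-1-yl acetate | CC1=C(OS(=O)(=O)C(F)(F)F)C(C)(C)C[C@H](OC(C)=O)C1 | intermediate
13 | (2E)-3-methylpent-2-en-4-yn-1-ol | C#C/C(C)=C/CO | starting material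
14 | (1R)-4-[(3E)-5-hydroxy-3-methylpent-3-en-1-yn-1-yl]-3,5,5-trimethylcyclohex-3-en-1-yl acetate | CC1=C(C#C/C(C)=C/CO)C(C)(C)C[C@H](OC(C)=O)C1 | intermediate
15 | (1R)-4-[(3E)-5-hydroxy-3-methylpent-3-en-1-yn-1-yl]-3,5,5-trimethylcyclohex-3-en-1-ol | CC1=C(C#C/C(C)=C/CO)C(C)(C)C[C@H](O)C1 | intermediate
16 | {(2E)-5-[(4R)-4-hydroxy-2,6,6-trimethylcyclohex-1-en-1-yl]-3-methylpent-2-en-4-yn-1-yl}(triphenyl)phosphonium bromide | CC1=C(C#C/C(C)=C/C[P+](c2ccccc2)(c2ccccc2)c2ccccc2)C(C)(C)C[C@H](O)C1.[Br-] | intermediate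
17 | 2,6,6-trimethylcyclohex-1-ene-1-carbaldehyde (β-cyclocitral) | CC1=C(C=O)C(C)(C)CCC1 | starting material
18 | (2,6,6-trimethylcyclohex-1-en-1-yl)methanol | CC1=C(CO)C(C)(C)CCC1 | intermediate
19 | [(1S,6S)-2,2,6-trimethyl-7-oxabicyclo[4.1.0]heptan-1-yl]methanol | OC[C@]12O[C@@]1(C)CCCC2(C)C | intermediate
20 | (1S,2R)-1-(hydroxymethyl)-2,6,6-trimethylcyclohexane-1,2-diol | OC[C@@]1(O)C(C)(C)CCC[C@@]1(C)O | intermediate
21 | (1R,2R)-1,2-dihydroxy-2,6,6-trimethylcyclohexane-1-carbaldehyde | O=C[C@@]1(O)C(C)(C)CCC[C@@]1(C)O | intermediate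
22 | ethyl (2E)-4-(diethoxyphosphoryl)-3-methylbut-2-enoate | CCOC(=O)/C=C(C)/CP(=O)(OCC)OCC | starting material
23 | lithium 1-(diethoxyphosphoryl)-4-ethoxy-2-methyl-4-oxobut-2-en-1-ide | CCOC(=O)C=C(C)[CH-]P(=O)(OCC)OCC.[Li+] | intermediate
24 | ethyl (2E,4E)-5-[(1R,2R)-1,2-dihydroxy-2,6,6-trimethylcyclohexyl]-3-methylpenta-2,4-dienoate | CCOC(=O)/C=C(C)/C=C/[C@@]1(O)C(C)(C)CCC[C@@]1(C)O | intermediate
25 | (1R,2R)-1-[(1E,3E)-5-hydroxy-3-methylpenta-1,3-dien-1-yl]-2,6,6-trimethylcyclohexane-1,2-diol | OC/C=C(C)/C=C/[C@@]1(O)C(C)(C)CCC[C@@]1(C)O | intermediate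
26 | {(2E,4E)-5-[(1R,2R)-1,2-dihydroxy-2,6,6-trimethylcyclohexyl]-3-methylpenta-2,4-dien-1-yl}(triphenyl)phosphonium bromide | [Br-].c1ccccc1[P+](c1ccccc1)(c1ccccc1)C/C=C(C)/C=C/[C@@]1(O)C(C)(C)CCC[C@@]1(C)O | intermediate
27 | (2E,4E,6E)-2,7-dimethylocta-2,4,6-trienedial | O=C/C(C)=C/C=C/C=C(C)/C=O | starting material
28 | (1R,2R)-2,6,6-trimethyl-1-[(1E,3E)-3-methyl-5-(triphenyl-λ5-phosphanylidene)penta-1,3-dien-1-yl]cyclohexane-1,2-diol | c1ccccc1P(c1ccccc1)(c1ccccc1)=C/C=C(C)/C=C/[C@@]1(O)C(C)(C)CCC[C@@]1(C)O | intermediate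
29 | (2E,4E,6E,8E,10E,12E)-13-[(1R,2R)-1,2-dihydroxy-2,6,6-trimethylcyclohexyl]-2,7,11-trimethyltrideca-2,4,6,8,10,12-hexaenal | O=C/C(C)=C/C=C/C=C(C)/C=C/C=C(C)/C=C/[C@@]1(O)C(C)(C)CCC[C@@]1(C)O | intermediate
30 | (1R)-3,5,5-trimethyl-4-[(3E)-3-methyl-5-(triphenyl-λ5-phosphanylidene)pent-3-en-1-yn-1-yl]cyclohex-3-en-1-ol | CC1=C(C#C/C(C)=C/C=P(c2ccccc2)(c2ccccc2)c2ccccc2)C(C)(C)C[C@H](O)C1 | intermediate
31 | (3R,5'R,6'R)-7,8-didehydro-5',6'-dihydro-β,β-carotene-3,5',6'-triol | CC1=C(C#C/C(C)=C/C=C/C(C)=C/C=C/C=C(C)/C=C/C=C(C)/C=C/[C@@]2(O)C(C)(C)CCC[C@@]2(C)O)C(C)(C)C[C@H](O)C1 | target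

**Step count and risks**

Total step count: 19. Longest linear sequence: 11 steps (steps 1–10, then step 19).

Steps most likely to fail:

1. Step 4. Enantiofacial control may erode if ring closure becomes stepwise after silyl transfer, or if a silyl-cation-catalysed background reaction competes; bond formation at the fully substituted diene terminus may also be slow. The fallback replaces catalyst control by auxiliary control; it sets out from 5 and comes back to the route at 10. Commercial (4R)-4-benzyl-1,3-oxazolidin-2-one is N-acylated with acryloyl chloride (n-BuLi, THF, −78 °C) to (4R)-4-benzyl-3-(prop-2-enoyl)-1,3-oxazolidin-2-one F1. F1 and 5 are combined with Et2AlCl (1.4 equiv, CH2Cl2, −78 °C); the benzyl group shields the same face of the aluminium-chelated imide in both bond-forming events, so the sense holds even for a stepwise Michael–Michael course, and the (4R)-auxiliary should give the imide adduct (4R)-4-benzyl-3-{[(1R)-3,5,5-trimethyl-4-{[tri(propan-2-yl)silyl]oxy}cyclohex-3-en-1-yl]carbonyl}-1,3-oxazolidin-2-one F2. Transamination with Me3Al and MeONHMe·HCl gives (1R)-N-methoxy-N,3,5,5-tetramethyl-4-{[tri(propan-2-yl)silyl]oxy}cyclohex-3-ene-1-carboxamide F3 with recovery of the auxiliary. CsF and PhN(SO2CF3)2 as in step 5 convert F3 into 10, which is then isolated and treated with MeMgBr as in the second half of step 6.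

2. Step 15. Retro-aldol ring opening or α-ketol rearrangement of the unprotected α,β-dihydroxy aldehyde may occur under the basic olefination conditions, and addition to the neopentylic aldehyde may be slow. The fallback masks the hydroxyl groups; it sets out from 20 and comes back at 24. Me3SiOTf and 2,6-lutidine convert 20 into (1S,2R)-2,6,6-trimethyl-1-[(trimethylsilyloxy)methyl]-1,2-bis(trimethylsilyloxy)cyclohexane F4. Swern oxidation ((COCl)2, DMSO, then Et3N), which oxidises primary trimethylsilyl ethers directly, gives (1R,2R)-2,6,6-trimethyl-1,2-bis(trimethylsilyloxy)cyclohexane-1-carbaldehyde F5. Olefination of F5 with 23 as in step 15 gives ethyl (2E,4E)-5-[(1R,2R)-2,6,6-trimethyl-1,2-bis(trimethylsilyloxy)cyclohexyl]-3-methylpenta-2,4-dienoate F6, and K2CO3 in MeOH removes the silyl groups to give 24.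

3. Step 19. Double-bond geometry may be lost: Z-olefin formation at C11=C12, and E/Z scrambling at the C9=C10 bond next to the alkyne through the allylic cation during salt formation in step 10. The fallback replaces the Wittig salt by a phosphonate made under non-ionising conditions; it sets out from 14 and comes back at 31. CBr4 and PPh3 (CH2Cl2, −20 °C) convert 14 into (1R)-4-[(3E)-5-bromo-3-methylpent-3-en-1-yn-1-yl]-3,5,5-trimethylcyclohex-3-en-1-yl acetate F7. An Arbuzov reaction with P(OEt)3 gives diethyl {(2E)-5-[(4R)-4-(acetyloxy)-2,6,6-trimethylcyclohex-1-en-1-yl]-3-methylpent-2-en-4-yn-1-yl}phosphonate F8. Horner–Wadsworth–Emmons olefination of 29 with F8 (KOtBu, THF, −40 °C) should give the E-configured 3-O-acetyl derivative of 31, F9, and K2CO3 in MeOH cleaves the acetate to give 31.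

**Further compounds**

F1 | step 4 | (4R)-4-benzyl-3-(prop-2-enoyl)-1,3-oxazolidin-2-one | C=CC(=O)N1[C@H](Cc2ccccc2)COC1=O
F2 | step 4 | (4R)-4-benzyl-3-{[(1R)-3,5,5-trimethyl-4-{[tri(propan-2-yl)silyl]oxy}cyclohex-3-en-1-yl]carbonyl}-1,3-oxazolidin-2-one | CC1=C(O[Si](C(C)C)(C(C)C)C(C)C)C(C)(C)C[C@H](C(=O)N2[C@H](Cc3ccccc3)COC2=O)C1
F3 | step 4 | (1R)-N-methoxy-N,3,5,5-tetramethyl-4-{[tri(propan-2-yl)silyl]oxy}cyclohex-3-ene-1-carboxamide | CC1=C(O[Si](C(C)C)(C(C)C)C(C)C)C(C)(C)C[C@H](C(=O)N(C)OC)C1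
F4 | step 15 | (1S,2R)-2,6,6-trimethyl-1-[(trimethylsilyloxy)methyl]-1,2-bis(trimethylsilyloxy)cyclohexane | C[Si](C)(C)OC[C@@]1(O[Si](C)(C)C)C(C)(C)CCC[C@@]1(C)O[Si](C)(C)C
F5 | step 15 | (1R,2R)-2,6,6-trimethyl-1,2-bis(trimethylsilyloxy)cyclohexane-1-carbaldehyde | O=C[C@@]1(O[Si](C)(C)C)C(C)(C)CCC[C@@]1(C)O[Si](C)(C)C
F6 | step 15 | ethyl (2E,4E)-5-[(1R,2R)-2,6,6-trimethyl-1,2-bis(trimethylsilyloxy)cyclohexyl]-3-methylpenta-2,4-dienoate | CCOC(=O)/C=C(C)/C=C/[C@@]1(O[Si](C)(C)C)C(C)(C)CCC[C@@]1(C)O[Si](C)(C)C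
F7 | step 19 | (1R)-4-[(3E)-5-bromo-3-methylpent-3-en-1-yn-1-yl]-3,5,5-trimethylcyclohex-3-en-1-yl acetate | CC1=C(C#C/C(C)=C/CBr)C(C)(C)C[C@H](OC(C)=O)C1
F8 | step 19 | diethyl {(2E)-5-[(4R)-4-(acetyloxy)-2,6,6-trimethylcyclohex-1-en-1-yl]-3-methylpent-2-en-4-yn-1-yl}phosphonate | CC1=C(C#C/C(C)=C/CP(=O)(OCC)OCC)C(C)(C)C[C@H](OC(C)=O)C1
F9 | step 19 | (3R,5'R,6'R)-5',6'-dihydroxy-7,8-didehydro-5',6'-dihydro-β,β-caroten-3-yl acetate | CC1=C(C#C/C(C)=C/C=C/C(C)=C/C=C/C=C(C)/C=C/C=C(C)/C=C/[C@@]2(O)C(C)(C)CCC[C@@]2(C)O)C(C)(C)C[C@H](OC(C)=O)C1
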